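The last reading stood at 10.0 d, and the flask with 41 mM of L was asked about at 15 d, which is 5.00 d further on.

| flask | L | remark | time |
|---|---|---|---|
| Tuesday's | 27 mM | run made earlier |  |
| Friday's | 62 mM | run made earlier |  |
| flask | 41 mM |  | 15 d |

| run | time / d | G / % | Q / % |
|---|---|---|---|
| Tuesday's | 0.500 | 1.2 | 24.1 |
| Tuesday's | 1.25 | 1.2 | 49.2 |
| Tuesday's | 2.50 | 5.3 | 67.5 |
| Tuesday's | 4.00 | 10.8 | 72.4 |
| Tuesday's | 5.00 | 13.0 | 73.4 |
| Tuesday's | 8.00 | 20.1 | 68.6 |
| Tuesday's | 10.0 | 25.2 | 65.7 |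
| Friday's | 0.500 | 0.8 | 24.2 |
| Friday's | 1.25 | 1.6 | 49.0 |
| Friday's | 2.50 | 5.2 | 67.5 |
| Friday's | 4.00 | 8.5 | 74.2 |
| Friday's | 5.00 | 11.5 | 72.5 |
| Friday's | 8.00 | 19.2 | 68.4 |
| Friday's | 10.0 | 25.0 | 63.5 |

(readings scatter by 0.5 percentage points)

- ratio of G to Q at 1.5 h
- ratio of G to Q at 15 d
- which of G and Q there is more of at 15 d

- the numbers in the tables scatter by 0.5 percentage points (one standard deviation)

I asked what a lead for G at 15 d requires. Tuesday's and Friday's runs, at 27 mM and 62 mM, read 73.4% and 72.5% of Q at 5.00 d, so I took the percentages to hold for the flask and averaged them. The mean reading of Q in the two runs fell from 68.5% at 8.00 d to 64.6% at 10.0 d. I call the fraction of Q lost per day, an apparent first-order constant, the drain constant 0.0293 d⁻¹. Over those readings the mean of G rose from 19.7% to 25.1%, a gain of 1.40 per point of Q lost. Integrating d[Q]/dt = −k[Q], with k the drain constant, from the means at 10.0 d gave: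

[Q] = 64.6% · exp(−0.0293 d⁻¹ · 5.00 d) = 55.8%

[G] = 25.1% + 1.40 · (64.6% − 55.8%) = 37.4%

So I expected Q to stay ahead of G, at a ratio of 0.670. On this reckoning, equal amounts at 15 d need Q to keep a fraction 0.745 of its mean at 10.0 d, which asks for a constant of 0.0589 d⁻¹, twice the one read. The time 1.5 h lies before the first reading, and I gave no figure for it.

The forecast gave ratios of G to Q of 0.002 at 1.5 h and 0.66 at 15 d, with Q ahead, “so Q still leads”.

The flask gave ratios of 0.0153 at 1.5 h and 0.646 at 15 d, with Q at 55.2% and G at 35.7%.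

    Z ⇌ Q (K = 6.00, k = 0.650 h⁻¹)
    L → Z (k = 0.0310 h⁻¹)
    Z ⇌ G (K = 220, k = 0.00940 h⁻¹)

Z, absent from the readings, stood in the flask at 9.09% at 15.0 d. Started from the flask's 69.6% of Q at 7.50 d, the drain constant gives 55.9% at 15 d.

For the neighbour with 10 mM of L, the same constant and percentages give 55.8% of Q and a ratio of 0.670. Computed, it held 55.2% of Q and 35.7% of G, a ratio of 0.646.

The earlier runs and the new flask stem from a simulated flask with made-up constants; the scatter is artificial.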